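**Retrosynthetic overview**

1. The ε-lactone is closed last: a silyl ester opens an (11S,12S)-epoxide at C12 with inversion; the epoxide comes from C8–OH-directed epoxidation of an (11E)-alkene, and the two acetates go on at the very end.
2. The oxolane (C4–O–C7, with C7 and C8) comes from a diol-directed, osmium-catalysed oxidative cyclisation of a macrocyclic (7Z)-ene-3,4-diol.
3. The 14-membered carbocycle is closed at C13–C14 by a photochemical nickel/iridium decarboxylative alkyl–allyl coupling (CO2 and phenoxide leave); this is the new key step.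
4. The open-chain acid comes from a chelate-controlled Grignard addition (C4–C5, sets C4) of a (Z,E)-dienyl bromide (homoprenyl bromide + propyne + oxirane) to a keto acetal cut out of (R)-carvone (C1 bought, C3 by Luche reduction).
5. Ring order: carbocycle, then oxolane, then lactone.

Assumption: C1–C20 are the cembrane locants of the target (C1 = ring CH bearing C15; C16 = lactone C=O; C17 = exocyclic CH2; C18–C20 = methyls on C4, C8, C12), C21 is the carvone carbon on C14 that is later lost as CO2, and the target SMILES is read as 1R,3R,4R,7S,8R,11S,12R.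

**Route**

Step 1
Reactants: 1 (R)-(−)-carvone
Product: 2 10-hydroxycarvone
Conditions: SeO2 (0.3 equiv), t-BuOOH, CH2Cl2, rt
Reagents that add atoms: tert-butyl hydroperoxide, CC(C)(C)OO
Why: SeO2 allylic oxidation (ene then [2,3]-sigmatropic shift) attacks the electron-rich isopropenyl group rather than the deactivated enone alkene and oxidises its methyl group, leaving the bought C1 stereocentre untouched.

Step 2
Reactants: 2 10-hydroxycarvone
Product: 3 enone acrylic acid
Conditions: TEMPO (0.2 equiv), PhI(OAc)2 (2.2 equiv), MeCN/H2O, rt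
Reagents that add atoms: water, O
Why: Oxoammonium (TEMPO/PhI(OAc)2) oxidation takes the primary allylic alcohol through the aldehyde hydrate to the acrylic acid without touching the enone or the stereocentre.

Step 3
Reactants: 3 enone acrylic acid
Product: 4 cis-hydroxy acid
Conditions: NaBH4, CeCl3·7H2O, MeOH, −40 → 0 °C
Reagents that add atoms: none
Why: Luche 1,2-reduction, in which hydride attacks axially on the half-chair that holds the C1 side chain pseudo-equatorial and gives the cis (pseudo-equatorial) alcohol, so C3 (R) is set by C1.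

Step 4
Reactants: 4 cis-hydroxy acid
Product: 6 keto methyl acetal, via lactol 5 (not isolated)
Conditions: O3, CH2Cl2/MeOH, −78 °C; Me2S; then PPTS (cat.), MeOH, rt
Reagents that add atoms: ozone, [O-][O+]=O; methanol, CO
Why: Chemoselective ozonolysis of the electron-rich trisubstituted ring alkene (the acrylic acid alkene is electron-poor) gives the C4 methyl ketone and an aldehyde that the C3 hydroxyl traps as a six-membered lactol, and acid-catalysed acetalisation then masks the aldehyde and makes O3 a chelating ring ether, with C1 and C3 unchanged.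

Step 5
Reactants: 7 5-bromo-2-methylpent-2-ene
Product: 8 (E)-bromo allylic alcohol
Conditions: SeO2 (0.1 equiv), t-BuOOH, CH2Cl2, rt
Reagents that add atoms: tert-butyl hydroperoxide, CC(C)(C)OO
Why: SeO2/t-BuOOH allylic oxidation of a trisubstituted alkene is selective for the (E)-methyl group, so only the (E)-allylic alcohol forms on this single-alkene substrate.

Step 6
Reactants: 8 (E)-bromo allylic alcohol
Product: 9 bromo allyl phenyl ether
Conditions: PhOH, PPh3, DIAD, THF, 0 °C → rt
Reagents that add atoms: phenol, Oc1ccccc1
Why: Mitsunobu etherification of the primary allylic alcohol goes by direct SN2 displacement without allylic shift and installs an aryloxy leaving group that tolerates Grignard, organocopper and hydroxide chemistry.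

Step 7
Reactants: 9 bromo allyl phenyl ether, 10 propyne, 11 oxirane
Product: 14 (3Z,7E)-dienol, via Grignard reagent 12 (not isolated), via alkenylcopper 13 (not isolated)
Conditions: Mg, Et2O; CuBr·SMe2, Et2O/Me2S, −45 °C; propyne, −25 °C; LiC≡C-n-Bu, then oxirane, THF, −78 → −20 °C; aq. NH4Cl
Reagents that add atoms: none
Why: Normant carbocupration, in which the alkylcopper adds syn across propyne with copper on the terminal carbon and the alkenylcopper (as its mixed alkynyl cuprate) opens oxirane with retention, so the two chains end up cis on the new trisubstituted alkene (Z).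

Step 8
Reactants: 14 (3Z,7E)-dienol
Product: 15 dienyl bromide
Conditions: CBr4, PPh3, CH2Cl2, 0 °C
Reagents that add atoms: carbon tetrabromide, BrC(Br)(Br)Br
Why: The Appel reaction converts the primary homoallylic alcohol to the bromide under neutral conditions that leave both alkenes and the allyl phenyl ether alone.

Step 9
Reactants: 6 keto methyl acetal, 15 dienyl bromide
Product: 17 tertiary alcohol acetal, via Grignard reagent 16 (not isolated)
Conditions: 15, Mg, THF, rt; 6, t-BuMgCl (1.0 equiv), THF, −78 °C; then 16 (1.3 equiv), −78 → −40 °C; aq. NH4Cl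
Reagents that add atoms: none
Why: Cram chelate-controlled Grignard addition, in which magnesium bridges the ketone oxygen and ring oxygen O3 and the nucleophile enters past the C3 hydrogen, anti to the ring CH2, giving the (4R) tertiary alcohol (3,4-syn), while the pre-formed carboxylate, the acetal and the acrylate are inert at −78 °C.

Step 10
Reactants: 17 tertiary alcohol acetal
Product: 19 δ-lactone acid, via lactol 18 (not isolated)
Conditions: AcOH/THF/H2O, 40 °C; then TEMPO (0.1 equiv), PhI(OAc)2 (1.2 equiv), CH2Cl2, rt
Reagents that add atoms: water, O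
Why: Mild aqueous acid hydrolyses the 2-deoxy-type methyl acetal to the lactol and oxoammonium oxidation turns it into the δ-lactone, which stores C21 as an acyl group on O3 without affecting the alkenes, the tertiary alcohol or the allyl phenyl ether.

Step 11
Reactants: 19 δ-lactone acid
Product: 21 macrocyclic diol acid, via dicesium salt 20 (not isolated)
Conditions: CsOH·H2O (2.0 equiv), THF/H2O, 0 °C, evaporate; CF3CO2H (1.0 equiv), [Ir{dF(CF3)ppy}2(dtbbpy)]PF6 (2 mol %), NiCl2(dme) (10 mol %), dtbbpy (15 mol %), DMSO (2 mM), 450 nm LEDs, 25 °C; cold aq. HCl to pH 4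
Reagents that add atoms: none
Why: Proposed new method: hydroxide opens the lactone to the δ-hydroxy carboxylate, the excited iridium photocatalyst oxidises this unactivated primary carboxylate (loss of CO2) to the C14 radical while zerovalent nickel ionises the allyl phenyl ether to a divalent π-allylnickel phenoxide (protonated by the acrylic acid so that phenoxide does not quench the photocatalyst), the tethered radical is captured to a trivalent alkyl(allyl)nickel that reductively eliminates at the unsubstituted allyl terminus C13 (E-alkene from the syn π-allyl) and the reduced photocatalyst returns monovalent nickel to the zerovalent state, closing the 14-membered ring redox-neutrally with no stereocentre formed or epimerised; the closest known reaction types are nickel/photoredox decarboxylative C(sp3)–C(sp3) coupling of carboxylic acids with alkyl halides and palladium/photoredox decarboxylative allylation of stabilised carboxylates, neither shown for an unactivated primary carboxylate with an allyl aryl ether or for a macrocyclisation.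

Step 12
Reactants: 21 macrocyclic diol acid
Product: 22 oxolane diol acid
Conditions: K2OsO2(OH)4 (5 mol %), pyridine N-oxide (3 equiv), citric acid (0.75 equiv), Cu(OTf)2 (0.5 equiv), MeCN/aq. phosphate buffer pH 6.5, 60 °C
Reagents that add atoms: pyridine N-oxide, [O-][n+]1ccccc1
Why: Diol-directed osmium-catalysed oxidative cyclisation, in which the 3,4-diol forms a hexavalent osmium glycolate that after oxidation to the octavalent state adds O4 and an oxo ligand suprafacially across the (7Z)-alkene, so the tether enforces the 2,5-cis oxolane (C7 S, controlled by C3/C4) and syn addition to the Z-alkene fixes C8 (R), while pyridine N-oxide is too weak an oxidant to dihydroxylate the remote alkene or the acrylate and pH 6.5 keeps the acid from lactonising onto O3.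

Step 13
Reactants: 22 oxolane diol acid
Product: 23 (11S,12S)-epoxide
Conditions: VO(acac)2 (10 mol %), t-BuOOH (1.5 equiv), 2,6-lutidine (1.2 equiv), PhMe, 0 °C → rt
Reagents that add atoms: tert-butyl hydroperoxide, CC(C)(C)OO
Why: Hydroxyl-directed epoxidation of the only alkene within reach of a hydroxyl, in which the C8 alkoxide and the adjacent ring oxygen are expected to bind pentavalent vanadium as a bidentate ligand, placing C7 axial and the C8 methyl equatorial in the chair-like oxygen-transfer transition state and delivering oxygen to the face of the (11E)-alkene that gives the (11S,12S)-epoxide (C11 and C12 controlled by C8), with lutidine holding the acid as carboxylate so the epoxide survives.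

Step 14
Reactants: 23 (11S,12S)-epoxide
Product: 26 lactone triol, via silyl ester 24 (not isolated), via silylated lactone 25 (not isolated)
Conditions: 1-(trimethylsilyl)imidazole (4 equiv), CH2Cl2, rt; then TMSOTf (0.1 equiv), −40 °C; then 1 M HCl/MeOH, 0 °C
Reagents that add atoms: none
Why: Silylation removes the nucleophilicity of the C3 and C8 hydroxyls and turns the acid into a silyl ester whose carbonyl oxygen opens the TMSOTf-activated epoxide 7-exo at the tertiary carbon C12 with inversion (12R) while the C11–O bond is retained (11S), an epoxide-opening lactonisation, after which acidic methanol strips the three silyl groups.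

Step 15
Reactants: 26 lactone triol
Product: 27 CNP0343714.4
Conditions: Ac2O, pyridine, DMAP (5 mol %), CH2Cl2, 0 °C → rt
Reagents that add atoms: acetic anhydride, CC(=O)OC(C)=O
Why: Acetylation with Ac2O/pyridine and catalytic DMAP esterifies the two secondary alcohols (C3 and C11) while the tertiary C8 alcohol does not react, and no stereocentre is touched.

**Compound list**

1 | (R)-(−)-carvone, (5R)-2-methyl-5-(prop-1-en-2-yl)cyclohex-2-en-1-one | CC1=CC[C@H](CC1=O)C(C)=C | starting material
2 | 10-hydroxycarvone, (5R)-5-(3-hydroxyprop-1-en-2-yl)-2-methylcyclohex-2-en-1-one | CC1=CC[C@H](CC1=O)C(=C)CO | intermediate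
3 | 2-[(1R)-4-methyl-5-oxocyclohex-3-en-1-yl]prop-2-enoic acid | CC1=CC[C@H](CC1=O)C(=C)C(=O)O | intermediate
4 | 2-[(1R,5R)-5-hydroxy-4-methylcyclohex-3-en-1-yl]prop-2-enoic acid (hydroxyl cis to the acrylic acid side chain) | CC1=CC[C@H](C[C@H]1O)C(=C)C(=O)O | intermediate
5 | 2-[(4S,6R)-6-acetyl-2-hydroxyoxan-4-yl]prop-2-enoic acid (lactol, both anomers; not isolated) | OC1C[C@H](C[C@@H](O1)C(C)=O)C(=C)C(=O)O | intermediate
6 | 2-[(4S,6R)-6-acetyl-2-methoxyoxan-4-yl]prop-2-enoic acid (both anomers) | COC1C[C@H](C[C@@H](O1)C(C)=O)C(=C)C(=O)O | intermediate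
7 | 5-bromo-2-methylpent-2-ene | CC(C)=CCCBr | starting material
8 | (2E)-5-bromo-2-methylpent-2-en-1-ol | BrCC/C=C(C)/CO | intermediate
9 | {[(2E)-5-bromo-2-methylpent-2-en-1-yl]oxy}benzene | BrCC/C=C(C)/COc1ccccc1 | intermediate
10 | propyne | CC#C | starting material
11 | oxirane | C1CO1 | starting material
12 | [(3E)-4-methyl-5-phenoxypent-3-en-1-yl]magnesium bromide (not isolated) | Br[Mg]CC/C=C(C)/COc1ccccc1 | intermediate
13 | [(1Z,5E)-2,6-dimethyl-7-phenoxyhepta-1,5-dien-1-yl]copper (not isolated) | [Cu]/C=C(C)\CC/C=C(C)/COc1ccccc1 | intermediate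
14 | (3Z,7E)-4,8-dimethyl-9-phenoxynona-3,7-dien-1-ol | OCC/C=C(C)\CC/C=C(C)/COc1ccccc1 | intermediate
15 | {[(2E,6Z)-9-bromo-2,6-dimethylnona-2,6-dien-1-yl]oxy}benzene | BrCC/C=C(C)\CC/C=C(C)/COc1ccccc1 | intermediate
16 | [(3Z,7E)-4,8-dimethyl-9-phenoxynona-3,7-dien-1-yl]magnesium bromide (not isolated) | Br[Mg]CC/C=C(C)\CC/C=C(C)/COc1ccccc1 | intermediate
17 | 2-[(4S,6R)-6-[(2R,5Z,9E)-2-hydroxy-6,10-dimethyl-11-phenoxyundeca-5,9-dien-2-yl]-2-methoxyoxan-4-yl]prop-2-enoic acid (both anomers) | COC1C[C@H](C[C@@H](O1)[C@](C)(O)CC/C=C(C)\CC/C=C(C)/COc1ccccc1)C(=C)C(=O)O | intermediate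
18 | 2-[(4S,6R)-2-hydroxy-6-[(2R,5Z,9E)-2-hydroxy-6,10-dimethyl-11-phenoxyundeca-5,9-dien-2-yl]oxan-4-yl]prop-2-enoic acid (lactol; not isolated) | OC1C[C@H](C[C@@H](O1)[C@](C)(O)CC/C=C(C)\CC/C=C(C)/COc1ccccc1)C(=C)C(=O)O | intermediate
19 | 2-[(2R,4S)-2-[(2R,5Z,9E)-2-hydroxy-6,10-dimethyl-11-phenoxyundeca-5,9-dien-2-yl]-6-oxooxan-4-yl]prop-2-enoic acid | O=C1C[C@H](C[C@@H](O1)[C@](C)(O)CC/C=C(C)\CC/C=C(C)/COc1ccccc1)C(=C)C(=O)O | intermediate
20 | dicesium (3S,5R,6R,9Z,13E)-3-(1-carboxylatoethenyl)-5,6-dihydroxy-6,10,14-trimethyl-15-phenoxypentadeca-9,13-dienoate (not isolated) | [Cs+].[Cs+].[O-]C(=O)C[C@H](C[C@@H](O)[C@](C)(O)CC/C=C(C)\CC/C=C(C)/COc1ccccc1)C(=C)C([O-])=O | intermediate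
21 | 2-[(1R,3R,4R,7Z,11E)-3,4-dihydroxy-4,8,12-trimethylcyclotetradeca-7,11-dien-1-yl]prop-2-enoic acid (cembrane locants) | C=C(C(=O)O)[C@H]1C[C@@H](O)[C@](C)(O)CC/C=C(C)\CC/C=C(C)/CC1 | intermediate
22 | 2-[(1R,3R,4R,7S,8R,11E)-3,8-dihydroxy-4,8,12-trimethyl-4,7-epoxycyclotetradec-11-en-1-yl]prop-2-enoic acid (cembrane locants; cis-2,5-disubstituted oxolane) | C=C(C(=O)O)[C@H]1C[C@@H](O)[C@@]2(C)CC[C@H](O2)[C@](C)(O)CC/C=C(C)/CC1 | intermediate
23 | 2-[(1R,3R,4R,7S,8R,11S,12S)-3,8-dihydroxy-4,8,12-trimethyl-4,7:11,12-diepoxycyclotetradecan-1-yl]prop-2-enoic acid (cembrane locants) | C=C(C(=O)O)[C@H]1C[C@@H](O)[C@@]2(C)CC[C@H](O2)[C@](C)(O)CC[C@@H]2O[C@@]2(C)CC1 | intermediate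
24 | trimethylsilyl ester 3,8-bis(trimethylsilyl) ether of 23 (not isolated) | C=C(C(=O)O[Si](C)(C)C)[C@H]1C[C@@H](O[Si](C)(C)C)[C@@]2(C)CC[C@H](O2)[C@](C)(O[Si](C)(C)C)CC[C@@H]2O[C@@]2(C)CC1 | intermediate
25 | 3,8,11-tris-O-(trimethylsilyl) derivative of 26 (not isolated) | C=C1C(=O)O[C@]2(C)CC[C@@H]1C[C@@H](O[Si](C)(C)C)[C@@]1(C)CC[C@H](O1)[C@](C)(O[Si](C)(C)C)CC[C@@H]2O[Si](C)(C)C | intermediate
26 | (1R,3R,4R,7S,8R,11S,12R)-3,8,11-trihydroxy-4,7-epoxycembr-15(17)-en-16,12-olide | C=C1C(=O)O[C@]2(C)CC[C@@H]1C[C@@H](O)[C@@]1(C)CC[C@H](O1)[C@](C)(O)CC[C@@H]2O | intermediate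
27 | CNP0343714.4, (1R,3R,4R,7S,8R,11S,12R)-3,11-diacetoxy-8-hydroxy-4,7-epoxycembr-15(17)-en-16,12-olide | C=C1C(=O)O[C@]2(C)CC[C@@H]1C[C@@H](OC(C)=O)[C@@]1(C)CC[C@H](O1)[C@](C)(O)CC[C@@H]2OC(C)=O | target

**Step count and risks**

Total steps: 15. Longest linear sequence: 11 steps (1–4 then 9–15 from carvone; equally 5–8 then 9–15 from 5-bromo-2-methylpent-2-ene).

Steps most likely to fail:

Step 11 (new macrocyclisation). Risks are protodecarboxylation, 1,5-hydrogen transfer from C3–H to the C14 radical, and slow ionisation of the allyl aryl ether by nickel. The fallback uses known chemistry, sets out from 19 and comes back at 21. Compound 19 is deprotonated with LiN(SiMe3)2 (3.2 equiv: carboxylate, tertiary alkoxide, lactone enolate) and added slowly to Pd(PPh3)4/LiCl in THF at high dilution. Tsuji–Trost allylic alkylation of the preformed lactone enolate by the π-allylpalladium from the allyl phenyl ether closes C13–C14 and gives the lactone-bridged macrocycle F1 (C14 epimers). CsOH opens the lactone to the dicesium salt of the C14-carboxy macrocycle F2. Acridinium-photocatalysed hydrodecarboxylation (9-mesityl-10-methylacridinium perchlorate, PhSSPh, 450 nm) then removes the secondary C14 carboxylate, which the acrylate carboxylate does not undergo, and delivers 21.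

Step 12 (oxidative cyclisation inside the macrocycle). Risks are transannular strain in reaching the alkene from the osmium glycolate and over-oxidation of the 11,12-alkene. The fallback moves the oxolane formation ahead of ring closure; it sets out from 19 and comes back at 22. Compound 19 is opened with CsOH to 20 and the open-chain diol is cyclised under the same osmium conditions; the only other electron-rich alkene is the deactivated allylic ether. This gives the dicesium salt of the oxolane seco acid F3, which is then submitted to the step 11 macrocyclisation and gives 22 directly.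

Step 13 (directed epoxidation). The facial sense rests on the chelated transition-state model, and the free C8 hydroxyl could open the epoxide to a second oxolane before step 14. The fallback replaces hydroxyl delivery by steric control; it sets out from 22 and comes back at 24. Compound 22 is persilylated with 1-(trimethylsilyl)imidazole to the trimethylsilyl ester 3,8-bis(trimethylsilyl) ether of 22 F4, which is epoxidised with dimethyldioxirane in acetone at −20 °C. With no free hydroxyl the reagent is steered only by the exposed face of the bridged macrocycle and cannot trigger oxolane formation. This gives 24, from which step 14 continues at the TMSOTf stage.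

**Further compounds**

F1 | step 11 | lactone-bridged macrocycle: 21 bearing a C14 carboxyl group lactonised onto O3 (C14 epimers) | C=C(C(=O)O)[C@H]1C[C@H]2OC(=O)C1C/C(C)=C/CC/C(C)=C\CC[C@@]2(C)O
F2 | step 11 | dicesium salt of the C14-carboxy derivative of 21 | [Cs+].[Cs+].C=C(C(=O)[O-])[C@H]1C[C@@H](O)[C@](C)(O)CC/C=C(C)\CC/C=C(C)/CC1C(=O)[O-]
F3 | step 12 | dicesium salt of the oxolane seco acid (20 after oxidative cyclisation; 4R,7S,8R in cembrane locants) | [Cs+].[Cs+].[O-]C(=O)C[C@H](C[C@@H](O)[C@@]1(C)CC[C@H](O1)[C@](C)(O)CC/C=C(C)/COc1ccccc1)C(=C)C([O-])=O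
F4 | step 13 | trimethylsilyl ester 3,8-bis(trimethylsilyl) ether of 22 | C=C(C(=O)O[Si](C)(C)C)[C@H]1C[C@@H](O[Si](C)(C)C)[C@@]2(C)CC[C@H](O2)[C@](C)(O[Si](C)(C)C)CC/C=C(C)/CC1
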